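Numbering: labdane numbering for the core (C16 = methyl on C13, C17 = methyl on C8, C18 = 4α carbon, C19 = 4β methyl, C20 = 10β methyl); the butenolide atoms are O1′, C2′ (carbonyl), C3′, C4′ (methyl-bearing) and C5′ (bonded to C15).

Assumption: 23 is taken in the open 6α-hydroxy-18-aldehyde form as drawn; its five-membered 18,6α-hemiacetal is only a ring tautomer, and the hemiacetal carbon C18 of 16, 17, 18, 21 and 22 is an anomeric mixture that is erased in the last step, so it carries no descriptor in their SMILES.

## Structural features

23 is a C25 terpenoid: a trans-fused decalin (rings A and B, labdane core) whose C9 carries a five-carbon chain ending in a 4-methylbutenolide joined through C5′. Six contiguous stereocentres sit on the decalin (C4, C5, C6, C8, C9, C10), with quaternary C4 and C10 and the tertiary carbinol C8. Two more, C15 and C5′, are adjacent to each other (threo, 15S,5′S) but lie several bonds from the core, beyond the (E)-trisubstituted C13=C14 alkene. The fragile groups are the butenolide (acidic C5′–H next to the carbinol, so epimerisation and retro-aldol cleavage with base), the allylic C15 alcohol (ionisation with acid), the tertiary 8-hydroxyl (elimination, oxa-Michael addition to a conjugated C13=C14 intermediate, hemiketal formation with a C13 ketone) and the neopentyl C18 aldehyde, which lies peri to the 6α-hydroxyl and can close to a hemiacetal. The core has the skeleton and configuration of a 6α-hydroxylabdane, so the real difficulties are two: to oxidise one unactivated methyl group, C18, beside C19, C20, C17 and C16, and to set C15/C5′ with no help from the core. The key step uses the fact that, on the A/B trans-decalin, the equatorial 6α-oxygen on ring B and the equatorial 4α-methyl on ring A are parallel and roughly 2.6 Å apart (C18–C4–C5–C6–O), whereas the axial β-methyls point away. An oxygen radical on O6 can therefore reach only C18, and in closing the ether it makes C4 a stereocentre of the required configuration.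

## Logic of the disconnections

23 to 22: two O–Si bonds are cut, at O8 and at the hemiacetal oxygen on C18; no skeletal bond is touched. The peri pair 6α-OH/18-CHO is most safely carried as its ring tautomer capped on oxygen, and O8 has to stay blocked while C13=C14 is conjugated. The gain is that 22 has neither a free aldehyde nor a free tertiary alcohol. The forward step must cleave both silyl groups without base (C5′–H) and without strong acid (allylic C15–OH).

22 to 18 and 20: the C15–C5′ bond is cut, the bond between the two remote stereocentres and the retron of a vinylogous aldol addition. The C25 skeleton falls into a C20 enal and a C5 dienol ether, and both side-chain stereocentres arise in one step. The forward step must be γ-selective, threo-selective and, because the core is too far away, controlled in its absolute sense by a catalyst.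

20 to 19: the O–Si bond of the dienol ether is cut, which leads to a commercial butenolide. The forward step only has to enolise toward the aromatic furan.

18 to 15 (through 17 and 16): the O–Si bond at C18 is cut and the oxidation levels of C15 and C18 are traced back to an ester and a lactone. One hydride reagent can then set both, and 15 contains only robust groups. The reduction has to stop at the lactol, and the following oxidation has to touch only the allylic alcohol.

15 to 13 and 14: the C13=C14 double bond is cut (carbonyl olefination). The side chain is shortened to a methyl ketone and a two-carbon phosphonate. The forward step has to give the (13E) geometry.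

13 to 11 (through 12): the C13 carbonyl is masked again and the C18 carbonyl is taken back to the CH2 of a cyclic ether. The ether is the direct product of a radical relay from O6, so the forward oxidation must attack only the ether methylene.

11 to 8: the O–C18 bond is cut; this is the disconnection that carries the plan. It removes the tetrahydrofuran ring and the C4 stereocentre and leaves a gem-dimethyl group. 8 is designed so that O6 is the only free hydroxyl, O8 is a tertiary silyl ether (a free 8-alkoxyl radical would fragment) and C13 is a ketal. The forward step must functionalise C18 and no other C–H bond.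

8 to 4 (through 7 and 6): the O8–Si bond, the O6–acetyl bond (in the sense of exchanging protection) and the C8–O bond are cut. O6 and O8 cannot be told apart once both are free, so O6 is acetylated before O8 exists and is released after O8 is silylated. The forward hydration must place oxygen on C8 from the α face.

4 to 1 (through 3 and 2): the dioxolane C–O bonds, the C13–C14 bond (with loss of C14 and C15) and the acetyl group on O6 are removed in turn. This arrives at a natural 6α-hydroxylabdane that already holds C5, C6, C9 and C10. The forward degradation must cleave the vinyl carbinol and spare C8=C17.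

## Other disconnections considered

Alternative 1: The cut is C5–C6 in ring B. Forward, a chiral triazolylidene carbene adds to the C6 aldehyde of the cyclohexadienone aldehyde A1, and the acyl-anion equivalent adds to C5 of the dienone (intramolecular Stetter reaction). This closes ring B and turns the prochiral C10 into a quaternary stereocentre in the cis-fused enedione A2.
- In its favour: a catalytic enantioselective entry that does not depend on a natural diterpene and opens both enantiomers and ring A analogues. The C6 oxygen arrives in place and the ring A enone is a handle for C4.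
- Against it here: A1 must already hold C8 and C9 in enantiopure form, so the catalyst works in a matched or mismatched pair. A2 has the cis ring fusion and needs epimerisation at C5. C4 would have to be built by two alkylations with control of which group ends α, the C3 oxygen and C1=C2 removed, the C6 ketone reduced to the equatorial alcohol, and the whole side chain grown from the C11 ether.
- Comparison: on structure, the chosen plan takes C5, C6, C9 and C10 from 1 and creates only C8 and C4, whereas this plan creates every centre. On mechanism, the Stetter step forms a skeletal C–C bond and a quaternary centre, which the chosen key step does not; on supply and flexibility it is the better approach. On step economy it is clearly worse; the sequence after A2 is estimated at well over twice the sixteen steps proposed.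

Alternative 2: The cuts are C5–C10 and C8–C9. Forward, Me2AlCl chelates the acyl oxazolidinone of triene A3 and the C5=C6(OSi)–C7=C8 diene adds to the C9=C10 enoyl unit, concertedly or as two Michael additions. This gives octalin A4 with both rings and four stereocentres (C5, C8, C9, C10) formed at once.
- In its favour: the highest gain in complexity per step of the four plans, and on this count it is better than the chosen key step. C18 is present from the start at the carboxyl level as one ester of the malonate, so no C–H oxidation is needed, and the 6-oxygen is in place. Lactonisation of a 6α-hydroxyl onto the 4α-ester would tell the two esters apart and lead to the same kind of 18,6α-lactone as in 12 to 15, a point of equal merit.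
- Against it here: C10 of the dienophile is fully substituted, so the cycloaddition should be slow and may turn stepwise, which puts the trans ring fusion and the endo relation at risk. C8 is formed as a C–H centre, so the tertiary 8α-hydroxyl must be introduced later by oxidation in the C7–C8 region. The 4β-ester must be reduced all the way to a methyl group at a neopentyl position, the C6 ketone reduced to the equatorial alcohol, and the side chain extended from the C11 imide.
- Comparison: on structure, it builds what the chosen plan obtains from 1. On mechanism, a pericyclic step under auxiliary control of four centres stands against a radical hydrogen transfer whose single new centre is fixed by geometry, so the stereochemical risk is higher for the alternative. On step economy, the adjustments after A4 make it considerably longer.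

Alternative 3: The cuts are C14–C15 and the C13–CH3 bond. Forward, Cp2ZrCl2-catalysed methylalumination of the terminal alkyne A5 adds methyl to C13 and aluminium to C14 in a syn sense. After transmetalation with ZnCl2 the alkenyl metal adds to the α-alkoxy aldehyde A6 to give the allylic alcohol A7.
- In its favour: syn-carbometalation defines the (E)-trisubstituted alkene completely, which is better than the olefination of step 10. C5′ comes from a small enantiopure aldehyde and C15 follows by chelation control, so the C15/C5′ pair needs no enantioselective catalyst; here it is at least the equal of step 15 and probably better.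
- Against it here: it is a side-chain union only and presupposes a core such as A5 in which C18 is already oxidised, so it would follow the chosen key step, not replace it. The alkyne must be made from the methyl ketone in extra steps. Excess AlMe3 is a Lewis acid toward the dimethyl acetal and the silyl ethers. A6 is an α-alkoxy β,γ-unsaturated aldehyde that can racemise or slip into conjugation. After A7 the butenolide must still be built by protecting-group exchange, acylation of O5′ with an acryloyl unit and ring-closing metathesis (second-generation Grubbs catalyst) onto the isopropenyl group.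
- Comparison: on structure, the same bonds of the side chain result, but C15–C5′ is bought with the aldehyde. On mechanism, a polar organometallic addition under 1,2-induction stands against a catalyst-controlled aldol addition. On step economy it is longer by roughly five steps, yet it would be a sound replacement for steps 10 to 15 if catalyst control in step 15 could not be reached.

Key step: step 7

## Route

Step 1
Reactants: 1 larixol
Product: 2 larixyl acetate, (13S)-6α-acetoxylabda-8(17),14-dien-13-ol
Conditions: Ac2O, pyridine, 4-(dimethylamino)pyridine (cat.), CH2Cl2, rt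
Reagents that add atoms: acetic anhydride, CC(=O)OC(C)=O
Why: Acylation of the secondary 6α-hydroxyl; the tertiary allylic 13-hydroxyl should not react under these conditions. The acetate shields the C6 carbinol from permanganate and later distinguishes O6 from O8; 2 is also an article of commerce, so the step can be skipped.

Step 2
Reactants: 2 larixyl acetate
Product: 3 6α-acetoxy-14,15-dinorlabd-8(17)-en-13-one
Conditions: KMnO4, MgSO4, acetone/H2O, 0 °C to rt
Reagents that add atoms: none
Why: Permanganate degradation of a tertiary vinyl carbinol: oxidative cleavage of the vinyl group and oxidative decarboxylation remove C15 and C14, and the carbinol oxygen becomes the C13 carbonyl oxygen. The hindered 1,1-disubstituted C8=C17 alkene should react more slowly, as in the known degradation of related 13-hydroxylabda-8(17),14-dienes.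

Step 3
Reactants: 3 6α-acetoxy-14,15-dinorlabd-8(17)-en-13-one
Product: 4 6α-acetoxy-13,13-ethylenedioxy-14,15-dinorlabd-8(17)-ene
Conditions: HOCH2CH2OH, pyridinium p-toluenesulfonate (cat.), toluene, reflux, azeotropic removal of water
Reagents that add atoms: ethylene glycol, OCCO
Why: Acid-catalysed ketalisation; the mild pyridinium acid should not move the exocyclic alkene. The dioxolane protects C13 from borohydride in step 4 and prevents hemiketal formation with the 8-hydroxyl.

Step 4
Reactants: 4 6α-acetoxy-13,13-ethylenedioxy-14,15-dinorlabd-8(17)-ene
Product: 6 6α-acetoxy-13,13-ethylenedioxy-14,15-dinorlabdan-8α-ol, via 17-acetoxymercurio 8α-alcohol 5 (not isolated)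
Conditions: Hg(OAc)2, THF/H2O, rt; then NaBH4, aq. NaOH, 0 °C
Reagents that add atoms: water, O
Why: Oxymercuration–demercuration (Markovnikov hydration): mercury binds C17, water attacks tertiary C8, and borohydride replaces mercury by hydrogen. Water should enter along the equatorial α trajectory because the axial β path is blocked by the syn-axial C20 methyl, which gives the 8α-alcohol with an axial C17 methyl.

Step 5
Reactants: 6 6α-acetoxy-13,13-ethylenedioxy-14,15-dinorlabdan-8α-ol
Product: 7 6α-acetoxy-13,13-ethylenedioxy-8α-(triethylsilyloxy)-14,15-dinorlabdane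
Conditions: Et3SiOTf, 2,6-lutidine, CH2Cl2, −78 to 0 °C
Reagents that add atoms: triethylsilyl trifluoromethanesulfonate, CC[Si](CC)(CC)OS(=O)(=O)C(F)(F)F
Why: Silylation of a hindered tertiary alcohol with a silyl triflate and a hindered pyridine base; ketone-derived dioxolanes tolerate these conditions at low temperature. The silyl ether blocks O8 as a radical site in step 7 and as a nucleophile later.

Step 6
Reactants: 7 6α-acetoxy-13,13-ethylenedioxy-8α-(triethylsilyloxy)-14,15-dinorlabdane
Product: 8 13,13-ethylenedioxy-8α-(triethylsilyloxy)-14,15-dinorlabdan-6α-ol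
Conditions: K2CO3, MeOH, rt to 40 °C
Reagents that add atoms: none
Why: Base-catalysed methanolysis of the acetate; the tertiary triethylsilyl ether and the ketal are stable to carbonate in methanol.

Step 7
Reactants: 8 13,13-ethylenedioxy-8α-(triethylsilyloxy)-14,15-dinorlabdan-6α-ol
Product: 11 6α,18-epoxy-13,13-ethylenedioxy-8α-(triethylsilyloxy)-14,15-dinorlabdane, via 6α-hypoiodite 9 (not isolated), via 18-iodo 6α-alcohol 10 (not isolated)
Conditions: PhI(OAc)2 (1.5 equiv), I2 (1 equiv), cyclohexane, hν (tungsten lamp), 25–40 °C
Reagents that add atoms: none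
Why: PhI(OAc)2 and I2 give acetyl hypoiodite, which converts the 6α-hydroxyl into hypoiodite 9, and visible light cleaves the weak O–I bond to the C6 alkoxyl radical. This radical takes a hydrogen atom from C18 through a six-membered chair-like transition state (O6, C6, C5, C4, C18, H; 1,5-hydrogen transfer), iodine traps the C18 radical as iodide 10, and the 6α-oxygen then displaces iodide, probably after oxidation of the iodide to a better leaving group, to give 11. The closest known reaction type is the hypoiodite reaction that forms tetrahydrofurans from methyl groups peri or 1,3-diaxial to a hydroxyl in steroids and terpenoids. The one ring formed, the tetrahydrofuran O–C6–C5–C4–C18, closes in the 5-exo-tet mode by O–C18 bond formation. The new stereocentre is C4: the reaction tells its two methyl groups apart, and the existing configurations at C5 and C6 decide the outcome, because only the equatorial 4α-methyl lies parallel to the equatorial C6–O bond while the axial C19 is gauche on the other side. The step needs site selectivity for C18 over C19, C20 and C17 and chemoselectivity over β-scission and ketone formation: the rigid trans-decalin keeps the axial β-methyls out of reach, β-scission of C5–C6 would give only a secondary radical and should be slower than the hydrogen transfer, and the silyl ether on O8 prevents a second alkoxyl radical that would break the C8–C9 bond. The dioxolane and the silyl ether should tolerate the acetic acid that is formed.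

Step 8
Reactants: 11 6α,18-epoxy-13,13-ethylenedioxy-8α-(triethylsilyloxy)-14,15-dinorlabdane
Product: 12 13,13-ethylenedioxy-8α-(triethylsilyloxy)-14,15-dinorlabdano-18,6α-lactone
Conditions: RuCl3 (cat.), NaIO4, NaHCO3, EtOAc/MeCN/H2O, rt
Reagents that add atoms: sodium periodate (oxygen source by way of RuO4), [Na+].[O-]I(=O)(=O)=O
Why: Ruthenium tetroxide oxidation of an ether α-methylene to the ester level (ether to lactone). The C18 methylene is exposed on the α face, whereas the only other α-hydrogen, 6β-H, is a methine flanked by the axial C19 and C20 methyls; bicarbonate keeps the medium near neutral for the ketal and the silyl ether.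

Step 9
Reactants: 12 13,13-ethylenedioxy-8α-(triethylsilyloxy)-14,15-dinorlabdano-18,6α-lactone
Product: 13 13-oxo-8α-(triethylsilyloxy)-14,15-dinorlabdano-18,6α-lactone
Conditions: pyridinium p-toluenesulfonate (cat.), acetone/H2O, 50 °C
Reagents that add atoms: water, O
Why: Mild acid-catalysed hydrolysis of the dioxolane; the lactone and the tertiary silyl ether should be stable to the pyridinium acid. With O8 silylated the freed ketone cannot form a hemiketal.

Step 10
Reactants: 13 13-oxo-8α-(triethylsilyloxy)-14,15-dinorlabdano-18,6α-lactone; 14 triethyl phosphonoacetate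
Product: 15 ethyl (13E)-6α,18-epoxy-18-oxo-8α-(triethylsilyloxy)labd-13-en-15-oate
Conditions: NaH, THF, 0 to 50 °C
Reagents that add atoms: none
Why: Horner–Wadsworth–Emmons olefination of a methyl ketone; reversible addition places the ester anti to the larger C12 chain and should give mainly the (13E)-enoate, the minor (13Z) isomer being removed by chromatography. The lactone has no α-hydrogen and a neopentyl carbonyl, so it should not interfere.

Step 11
Reactants: 15 ethyl (13E)-6α,18-epoxy-18-oxo-8α-(triethylsilyloxy)labd-13-en-15-oate
Product: 16 (13E)-6α,18-epoxy-8α-(triethylsilyloxy)labd-13-ene-15,18-diol (18,6α-lactol, both C18 anomers)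
Conditions: i-Bu2AlH (4 equiv), CH2Cl2, −78 °C; aq. potassium sodium tartrate
Reagents that add atoms: none
Why: Hydride reduction: at −78 °C the lactone should stop at the lactol oxidation level, while the conjugated ester is reduced 1,2 to the allylic alcohol. One operation thus brings C18 to the aldehyde level and C15 to the alcohol level; C18 forms as an anomeric mixture of no consequence.

Step 12
Reactants: 16 (13E)-6α,18-epoxy-8α-(triethylsilyloxy)labd-13-ene-15,18-diol
Product: 17 (13E)-6α,18-epoxy-18-hydroxy-8α-(triethylsilyloxy)labd-13-en-15-al
Conditions: MnO2 (activated, excess), CH2Cl2, rt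
Reagents that add atoms: none
Why: Activated MnO2 oxidises allylic alcohols chemoselectively; the saturated neopentyl lactol should react far more slowly. The enal is carried on promptly, because 3-methyl-2-enals can equilibrate E/Z on long exposure to acid or base.

Step 13
Reactants: 17 (13E)-6α,18-epoxy-18-hydroxy-8α-(triethylsilyloxy)labd-13-en-15-al
Product: 18 (13E)-6α,18-epoxy-8α,18-bis(triethylsilyloxy)labd-13-en-15-al
Conditions: Et3SiCl, imidazole, 4-(dimethylamino)pyridine (cat.), CH2Cl2, 0 °C to rt
Reagents that add atoms: chlorotriethylsilane, CC[Si](CC)(CC)Cl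
Why: Silylation of the hemiacetal hydroxyl gives a fluoride-labile O-silyl acetal, so no acidic acetal hydrolysis is needed at the end. If some open hydroxy aldehyde were silylated on O6 instead, that material would also converge on 23 in step 16.

Step 14
Reactants: 19 4-methylfuran-2(5H)-one
Product: 20 4-methyl-2-(trimethylsilyloxy)furan
Conditions: Me3SiOTf, Et3N, Et2O, 0 °C
Reagents that add atoms: trimethylsilyl trifluoromethanesulfonate, C[Si](C)(C)OS(=O)(=O)C(F)(F)F
Why: Soft enolisation and O-silylation of the butenolide gives the aromatic 2-silyloxyfuran, the nucleophile of the vinylogous aldol addition. The compound is moisture-sensitive and is used directly.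

Step 15
Reactants: 18 (13E)-6α,18-epoxy-8α,18-bis(triethylsilyloxy)labd-13-en-15-al; 20 4-methyl-2-(trimethylsilyloxy)furan
Product: 22 (5′S)-5′-[(13E,15S)-6α,18-epoxy-15-hydroxy-8α,18-bis(triethylsilyloxy)labd-13-en-15-yl]-4′-methylfuran-2′(5′H)-one, via 15-O-trimethylsilyl ether 21 (not isolated)
Conditions: Ti(OiPr)4 (20 mol %), (R)-1,1′-bi-2-naphthol (20 mol %), Et2O, −20 °C; then aq. citric acid, 0 °C
Reagents that add atoms: none
Why: Catalytic enantioselective vinylogous Mukaiyama aldol addition: the silyloxyfuran reacts at C5′ (γ-position) with the Lewis-acid-bound aldehyde, and Lewis-acid-promoted additions of 2-silyloxyfurans to aldehydes favour the threo (15,5′-syn) adduct needed here. The core is too remote to influence the new centres, so the titanium binaphtholate must direct the furan to the Re face of the enal (15S, and with the threo preference 5′S); the (R) ligand is proposed and the (S) ligand is used if the sense proves opposite. The brief citric acid work-up should cleave only the trimethylsilyl ether of 21.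

Step 16
Reactants: 22 (5′S)-5′-[(13E,15S)-6α,18-epoxy-15-hydroxy-8α,18-bis(triethylsilyloxy)labd-13-en-15-yl]-4′-methylfuran-2′(5′H)-one
Product: 23 (5′S)-5′-[(13E,15S)-6α,8α,15-trihydroxy-18-oxolabd-13-en-15-yl]-4′-methylfuran-2′(5′H)-one
Conditions: HF·pyridine, pyridine, THF, 0 °C to rt
Reagents that add atoms: none
Why: Fluoride cleaves both Si–O bonds, and the freed hemiacetal is the ring tautomer of the 6α-hydroxy-18-aldehyde. The buffered, weakly acidic medium avoids epimerisation at C5′ and retro-aldol cleavage (base) as well as ionisation of the allylic C15 alcohol (strong acid).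

## Compound list

1 | larixol, (13S)-labda-8(17),14-diene-6α,13-diol | C=C[C@@](C)(O)CC[C@@H]1[C@@]2(C)CCCC(C)(C)[C@@H]2[C@@H](O)CC1=C | starting material
2 | larixyl acetate, (13S)-6α-acetoxylabda-8(17),14-dien-13-ol | C=C[C@@](C)(O)CC[C@@H]1[C@@]2(C)CCCC(C)(C)[C@@H]2[C@@H](OC(C)=O)CC1=C | intermediate
3 | 6α-acetoxy-14,15-dinorlabd-8(17)-en-13-one | CC(=O)CC[C@@H]1[C@@]2(C)CCCC(C)(C)[C@@H]2[C@@H](OC(C)=O)CC1=C | intermediate
4 | 6α-acetoxy-13,13-ethylenedioxy-14,15-dinorlabd-8(17)-ene | CC1(OCCO1)CC[C@@H]1[C@@]2(C)CCCC(C)(C)[C@@H]2[C@@H](OC(C)=O)CC1=C | intermediate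
5 | 17-(acetoxymercurio)-6α-acetoxy-13,13-ethylenedioxy-14,15-dinorlabdan-8α-ol | CC1(OCCO1)CC[C@@H]1[C@@]2(C)CCCC(C)(C)[C@@H]2[C@@H](OC(C)=O)C[C@@]1(C[Hg]OC(C)=O)O | intermediate (not isolated)
6 | 6α-acetoxy-13,13-ethylenedioxy-14,15-dinorlabdan-8α-ol | CC1(OCCO1)CC[C@@H]1[C@@]2(C)CCCC(C)(C)[C@@H]2[C@@H](OC(C)=O)C[C@@]1(C)O | intermediate
7 | 6α-acetoxy-13,13-ethylenedioxy-8α-(triethylsilyloxy)-14,15-dinorlabdane | CC1(OCCO1)CC[C@@H]1[C@@]2(C)CCCC(C)(C)[C@@H]2[C@@H](OC(C)=O)C[C@@]1(C)O[Si](CC)(CC)CC | intermediate
8 | 13,13-ethylenedioxy-8α-(triethylsilyloxy)-14,15-dinorlabdan-6α-ol | CC1(OCCO1)CC[C@@H]1[C@@]2(C)CCCC(C)(C)[C@@H]2[C@@H](O)C[C@@]1(C)O[Si](CC)(CC)CC | intermediate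
9 | 13,13-ethylenedioxy-6α-(iodooxy)-8α-(triethylsilyloxy)-14,15-dinorlabdane | CC1(OCCO1)CC[C@@H]1[C@@]2(C)CCCC(C)(C)[C@@H]2[C@@H](OI)C[C@@]1(C)O[Si](CC)(CC)CC | intermediate (not isolated)
10 | 13,13-ethylenedioxy-18-iodo-8α-(triethylsilyloxy)-14,15-dinorlabdan-6α-ol | CC1(OCCO1)CC[C@@H]1[C@@]2(C)CCC[C@@](C)(CI)[C@@H]2[C@@H](O)C[C@@]1(C)O[Si](CC)(CC)CC | intermediate (not isolated)
11 | 6α,18-epoxy-13,13-ethylenedioxy-8α-(triethylsilyloxy)-14,15-dinorlabdane | CC1(OCCO1)CC[C@@H]1[C@@]2(C)CCC[C@@](C)(CO3)[C@@H]2[C@@H]3C[C@@]1(C)O[Si](CC)(CC)CC | intermediate
12 | 13,13-ethylenedioxy-8α-(triethylsilyloxy)-14,15-dinorlabdano-18,6α-lactone | CC1(OCCO1)CC[C@@H]1[C@@]2(C)CCC[C@@](C)(C(=O)O3)[C@@H]2[C@@H]3C[C@@]1(C)O[Si](CC)(CC)CC | intermediate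
13 | 13-oxo-8α-(triethylsilyloxy)-14,15-dinorlabdano-18,6α-lactone | CC(=O)CC[C@@H]1[C@@]2(C)CCC[C@@](C)(C(=O)O3)[C@@H]2[C@@H]3C[C@@]1(C)O[Si](CC)(CC)CC | intermediate
14 | triethyl phosphonoacetate | CCOC(=O)CP(=O)(OCC)OCC | starting material
15 | ethyl (13E)-6α,18-epoxy-18-oxo-8α-(triethylsilyloxy)labd-13-en-15-oate | CCOC(=O)/C=C(\C)CC[C@@H]1[C@@]2(C)CCC[C@@](C)(C(=O)O3)[C@@H]2[C@@H]3C[C@@]1(C)O[Si](CC)(CC)CC | intermediate
16 | (13E)-6α,18-epoxy-8α-(triethylsilyloxy)labd-13-ene-15,18-diol (lactol, both C18 anomers) | OC/C=C(\C)CC[C@@H]1[C@@]2(C)CCC[C@@](C)(C(O)O3)[C@@H]2[C@@H]3C[C@@]1(C)O[Si](CC)(CC)CC | intermediate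
17 | (13E)-6α,18-epoxy-18-hydroxy-8α-(triethylsilyloxy)labd-13-en-15-al (both C18 anomers) | O=C/C=C(\C)CC[C@@H]1[C@@]2(C)CCC[C@@](C)(C(O)O3)[C@@H]2[C@@H]3C[C@@]1(C)O[Si](CC)(CC)CC | intermediate
18 | (13E)-6α,18-epoxy-8α,18-bis(triethylsilyloxy)labd-13-en-15-al (both C18 anomers) | O=C/C=C(\C)CC[C@@H]1[C@@]2(C)CCC[C@@](C)(C(O[Si](CC)(CC)CC)O3)[C@@H]2[C@@H]3C[C@@]1(C)O[Si](CC)(CC)CC | intermediate
19 | 4-methylfuran-2(5H)-one | CC1=CC(=O)OC1 | starting material
20 | 4-methyl-2-(trimethylsilyloxy)furan | Cc1coc(O[Si](C)(C)C)c1 | intermediate
21 | (5′S)-5′-[(13E,15S)-6α,18-epoxy-8α,18-bis(triethylsilyloxy)-15-(trimethylsilyloxy)labd-13-en-15-yl]-4′-methylfuran-2′(5′H)-one | CC1=CC(=O)O[C@@H]1[C@@H](O[Si](C)(C)C)/C=C(\C)CC[C@@H]1[C@@]2(C)CCC[C@@](C)(C(O[Si](CC)(CC)CC)O3)[C@@H]2[C@@H]3C[C@@]1(C)O[Si](CC)(CC)CC | intermediate (not isolated)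
22 | (5′S)-5′-[(13E,15S)-6α,18-epoxy-15-hydroxy-8α,18-bis(triethylsilyloxy)labd-13-en-15-yl]-4′-methylfuran-2′(5′H)-one | CC1=CC(=O)O[C@@H]1[C@@H](O)/C=C(\C)CC[C@@H]1[C@@]2(C)CCC[C@@](C)(C(O[Si](CC)(CC)CC)O3)[C@@H]2[C@@H]3C[C@@]1(C)O[Si](CC)(CC)CC | intermediate
23 | (5′S)-5′-[(13E,15S)-6α,8α,15-trihydroxy-18-oxolabd-13-en-15-yl]-4′-methylfuran-2′(5′H)-one (CNP0112578.1) | CC1=CC(=O)O[C@@H]1[C@@H](O)/C=C(\C)CC[C@@H]1[C@@]2(C)CCC[C@@](C)(C=O)[C@@H]2[C@@H](O)C[C@@]1(C)O | target

## Step count and least certain steps

Total step count: 16. Longest linear sequence: 15 steps (steps 1 to 13, 15 and 16); step 14 prepares the furan separately.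

Step 7 (key step). Most likely to go wrong: diversion of hypoiodite 9 or of the C6 alkoxyl radical (oxidation of the carbinol to the 6-ketone, β-scission of C5–C6, or incomplete closure of iodide 10), because the oxidising medium offers these paths beside the hydrogen transfer. Fallback (Barton nitrite photolysis, which brings C18 directly to the aldehyde level without an oxidant):
- From 8, nitrosyl chloride in pyridine gives the 6α-nitrite ester F1.
- Irradiation (Hg lamp, borosilicate filter, benzene) cleaves O–NO, the same 1,5-hydrogen transfer takes place and NO recombines at C18 to the 18-nitroso 6α-alcohol F2, which tautomerises to the 18-oxime F3.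
- Reductive hydrolysis of the oxime (TiCl3, NH4OAc buffer, aqueous dioxane) gives the 18,6α-lactol F4.
- Oxidation of the lactol (Pr4N[RuO4] cat., N-methylmorpholine N-oxide, CH2Cl2) returns to the route at 12, bypassing 11 and step 8.

Step 8. Most likely to go wrong: loss or oxidative cleavage of the dioxolane in the aqueous oxidising medium, and slower attack on other C–H bonds once the ether is consumed. Fallback (change of order, so that no acid- or oxidant-sensitive ketal is present): from 11 the ketal is hydrolysed first (pyridinium p-toluenesulfonate, aqueous acetone) to the 6α,18-epoxy-13-ketone F5, whose methyl ketone is inert to RuO4. Oxidation of F5 under the conditions of step 8 gives 13 directly, where the route is rejoined. If the ether oxidation itself proved unselective, the nitrite sequence described under step 7 reaches 12 without it.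

Step 15. Most likely to go wrong: poor facial selectivity at the aldehyde, because the stereocentres of the core are too far away to help and the catalyst is not matched to a β,β-disubstituted enal; the 4-methyl group of the furan may also erode the threo preference. Ionisation of the silyl acetal at C18 by the Lewis acid is a lesser risk. Fallback (resolution in place of asymmetric induction): from 18 and 20 the addition is run with an achiral promoter (BF3·OEt2, CH2Cl2, −78 °C), relying only on the intrinsic threo preference. This should give 22 together with its (15R,5′R) isomer F6; the two are diastereomers because of the enantiopure core and are separated by preparative chromatography, so the route is rejoined at 22. The separation may be demanding, since the two differ only far from the core.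

Step 4. Most likely to go wrong: attack of water from the β face (8β-alcohol) or partial loss of the 6-acetate in the alkaline borohydride stage. Fallback (epoxide route, in which the face of a peracid attack fixes C8): from 4, mCPBA should epoxidise C8=C17 from the less hindered α face to the 8α,17-epoxide F7. LiAlH4 opens the epoxide at C17 and removes the acetate to give the 6α,8α-diol F8. Acetylation (Ac2O, pyridine) should take place only at the secondary 6α-hydroxyl and returns to the route at 6.

## Further compounds

F1 | step 7 | 13,13-ethylenedioxy-8α-(triethylsilyloxy)-14,15-dinorlabdan-6α-yl nitrite | CC1(OCCO1)CC[C@@H]1[C@@]2(C)CCCC(C)(C)[C@@H]2[C@@H](ON=O)C[C@@]1(C)O[Si](CC)(CC)CC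
F2 | step 7 | 13,13-ethylenedioxy-18-nitroso-8α-(triethylsilyloxy)-14,15-dinorlabdan-6α-ol | CC1(OCCO1)CC[C@@H]1[C@@]2(C)CCC[C@@](C)(CN=O)[C@@H]2[C@@H](O)C[C@@]1(C)O[Si](CC)(CC)CC
F3 | step 7 | (E)-oxime of 13,13-ethylenedioxy-6α-hydroxy-8α-(triethylsilyloxy)-14,15-dinorlabdan-18-al | CC1(OCCO1)CC[C@@H]1[C@@]2(C)CCC[C@@](C)(/C=N/O)[C@@H]2[C@@H](O)C[C@@]1(C)O[Si](CC)(CC)CC
F4 | step 7 | 6α,18-epoxy-13,13-ethylenedioxy-8α-(triethylsilyloxy)-14,15-dinorlabdan-18-ol (lactol, both C18 anomers) | CC1(OCCO1)CC[C@@H]1[C@@]2(C)CCC[C@@](C)(C(O)O3)[C@@H]2[C@@H]3C[C@@]1(C)O[Si](CC)(CC)CC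
F5 | step 8 | 6α,18-epoxy-8α-(triethylsilyloxy)-14,15-dinorlabdan-13-one | CC(=O)CC[C@@H]1[C@@]2(C)CCC[C@@](C)(CO3)[C@@H]2[C@@H]3C[C@@]1(C)O[Si](CC)(CC)CC
F6 | step 15 | (5′R)-5′-[(13E,15R)-6α,18-epoxy-15-hydroxy-8α,18-bis(triethylsilyloxy)labd-13-en-15-yl]-4′-methylfuran-2′(5′H)-one | CC1=CC(=O)O[C@H]1[C@H](O)/C=C(\C)CC[C@@H]1[C@@]2(C)CCC[C@@](C)(C(O[Si](CC)(CC)CC)O3)[C@@H]2[C@@H]3C[C@@]1(C)O[Si](CC)(CC)CC
F7 | step 4 | 6α-acetoxy-8α,17-epoxy-13,13-ethylenedioxy-14,15-dinorlabdane | CC1(OCCO1)CC[C@@H]1[C@@]2(C)CCCC(C)(C)[C@@H]2[C@@H](OC(C)=O)C[C@@]1(C2)O2
F8 | step 4 | 13,13-ethylenedioxy-14,15-dinorlabdane-6α,8α-diol | CC1(OCCO1)CC[C@@H]1[C@@]2(C)CCCC(C)(C)[C@@H]2[C@@H](O)C[C@@]1(C)O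
A1 | alternative 1 | 3-[(tert-butyldimethylsilyl)oxy]-5-[(4-methoxybenzyl)oxy]-3-methyl-4-(1-methyl-4-oxocyclohexa-2,5-dien-1-yl)pentanal, C8 and C9 configured as in 23 | COc1ccc(COC[C@H](C2(C)C=CC(=O)C=C2)[C@@](C)(CC=O)O[Si](C)(C)C(C)(C)C)cc1
A2 | alternative 1 | cis-fused (5β-H) 8α-[(tert-butyldimethylsilyl)oxy]-9-[(4-methoxybenzyl)oxymethyl]-8β,10β-dimethyloctal-1-ene-3,6-dione | COc1ccc(COC[C@@H]2[C@@]3(C)C=CC(=O)C[C@H]3C(=O)C[C@@]2(C)O[Si](C)(C)C(C)(C)C)cc1
A3 | alternative 2 | dimethyl malonate triene: (S)-4-benzyl-N-[(E)-3-methylenoyl]oxazolidin-2-one joined through C1–C3 to C4(CO2Me)2 and the (5Z,7E)-6-(tert-butyldimethylsilyloxy)diene | O=C(N1C(=O)OC[C@@H]1Cc1ccccc1)/C=C(\C)CCCC(C(=O)OC)(C(=O)OC)/C=C(O[Si](C)(C)C(C)(C)C)/C=C/C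
A4 | alternative 2 | trans-fused octalin silyl enol ether (C6=C7) with C9 acyl oxazolidinone, 8β-methyl, 10β-methyl, 5α-H and C4 dimethyl malonate | O=C(N1C(=O)OC[C@@H]1Cc1ccccc1)[C@@H]1[C@@]2(C)CCCC(C(=O)OC)(C(=O)OC)[C@@H]2C(O[Si](C)(C)C(C)(C)C)=C[C@@H]1C
A5 | alternative 3 | 18,18-dimethoxy-6α,8α-bis(triethylsilyloxy)-14,15,16-trinorlabd-13-yne | C#CCC[C@@H]1[C@@]2(C)CCC[C@@](C)(C(OC)OC)[C@@H]2[C@@H](O[Si](CC)(CC)CC)C[C@@]1(C)O[Si](CC)(CC)CC
A6 | alternative 3 | (S)-2-[(4-methoxybenzyl)oxy]-3-methylbut-3-enal | C=C(C)[C@H](OCc1ccc(OC)cc1)C=O
A7 | alternative 3 | (13E,15S)-allylic alcohol with O-(4-methoxybenzyl) and isopropenyl on the future C5′, 18,18-dimethoxy and 6α,8α-bis(triethylsilyloxy) groups | C=C(C)[C@H](OCc1ccc(OC)cc1)[C@@H](O)/C=C(\C)CC[C@@H]1[C@@]2(C)CCC[C@@](C)(C(OC)OC)[C@@H]2[C@@H](O[Si](CC)(CC)CC)C[C@@]1(C)O[Si](CC)(CC)CC
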